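Of the starting material lost in the ochre run between 10.0 min and 30.0 min, 15.1 % appeared as product. This branch share, a selectivity read from four readings with their scatter, is the quantity to carry.

in all of them: starting material 20 mM; free catalyst 2 mol%

| charge | partner | remark |
|---|---|---|
| red | 0.55 equiv | run made earlier |
| ochre | 0.83 equiv | run made earlier |
| flask | 1.10 equiv |  |

- red (time / min: product / %, starting material / %): 2.50: 0, 94.7; 4.00: 0, 90.9; 8.00: 1.5, 83.7; 12.0: 3.0, 78.5; 20.0: 4.8, 66.6; 30.0: 5.8, 53.3
- ochre (time / min: product / %, starting material / %): 5.00: 0.5, 90.3; 10.0: 2.3, 81.4; 15.0: 3.8, 73.4; 20.0: 4.1, 65.8; 25.0: 5.5, 59.8; 30.0: 6.5, 53.6

(standard deviation of a reading: 0.5 percentage points)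

* factor on the rate of making product when 50 % of the starting material are converted if free catalyst is charged twice over
* factor on the rate when 50 % of the starting material are converted if free catalyst is charged at 0.2 mol% instead

- no earlier run changes the charge of free catalyst; that part of a forecast is a guess

In the first minutes of the red run, starting material has fallen to 90.9 % at 4.00 min while product still reads 0 %, so something stands between them. At 30.0 min, starting material reads 53.3 % in the red run and 53.6 % in the ochre run, although partner differs, 0.55 equiv against 0.83 equiv. In the middle of the ochre run, the material found in neither column grows from 16.3 % at 10.0 min to 39.9 % at 30.0 min, far more than the 2 mol% of catalyst charged. That missing material grows by a factor of 2.45, yet product keeps roughly in step with the loss of starting material, so the reading taken here is that more material leaves by a side branch than becomes product. The red run gives a similar share, 14.1 %, from 8.00 min on. At the end of the flask, the same share puts product near 15.1 % of the charge.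

The reckoning made here is a guess, since no earlier run changes the catalyst. It supposes that free catalyst acts in two steps: it consumes starting material, and it captures what is released, against a loss that needs no catalyst. Capture over loss is then 0.178, proportional to catalyst, and the rate of making product is the rate of losing starting material times the share. At 50 % conversion, doubling the catalyst doubles the rate of losing starting material and also doubles capture over loss, which raises the share to 26.3 %. Together these give a factor of 3.48. At 0.2 mol%, the same rule gives 0.0116. The forecast gives other numbers, 1.9 and 0.12, from a “saturated, catalyst-limited step, which predicts rate proportional to catalyst”.

The simulation gives 3.43 and 0.0117.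

    starting material + free catalyst ⇌ free catalyst + open intermediate (K = 1.50, k = 53.7 /M/min)
    free catalyst + open intermediate ⇌ catalyst intermediate (K = 71.0 /M, k = 209 /M/min)
    partner + catalyst intermediate → free catalyst + product (k = 616 /M/min)
    open intermediate → decomposed reagent (k = 0.363 /min)

At 15.9 min in the flask, open intermediate goes to decomposed reagent 4.4 times as fast as free catalyst takes it up (forward rate of that step alone), with a half-life of 1.9 min by that loss, while free catalyst, the resting state, is 99.3 % of the catalyst at 33.6 min. After 400 min the flask holds 15.6 % product against 84.3 % decomposed reagent, where the ochre readings gave a branch share of 15.1 %.

The data are simulated for an exercise, and the scatter is random.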